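## Structural features

Numbering used throughout: C1 is the ring carbon bearing the isopropenyl group (C15–C17), C2 the acetoxy carbon, C3=C4 the alkene with the acetoxymethyl carbon C18 on C4, C7 the carbinol, C8 the carbon bearing the exocyclic methylene C19, C11=C12 the alkene with a methyl group on C12, and C14 the ring carbon that closes back to C1.

The target is a cembrane-type diterpenoid built on a single fourteen-membered carbocycle with no second ring. C1 (R) and C2 (S) are neighbours and stand anti when C3–C2–C1–C15 is drawn as a zigzag. C7 (R) is four ring atoms away from them, so it cannot be set by relay from the C1/C2 pair. Both ring alkenes are trisubstituted: C11=C12 is E in the geranyl sense, and at C3=C4 the ring carbons C2 and C5 are cis while C2 and C18 are trans. The fragile groups are the two allylic acetates (cleaved by hydride or base, ionised by zerovalent palladium), the secondary allylic alcohol at C7, and the 1,1-disubstituted alkenes at C8 and C15, which migrate under acid. The real difficulty is to close the large ring without risking an alkene geometry or a stereocentre, and to tell three oxygen functions apart so that only C7 ends free. The key step uses the C9–C10 bond, the only ring bond flanked by allylic sp3 carbons on both sides. C10 belongs to the geranyl-type unit C10–C11=C12 and can carry a sulfone-stabilised carbanion; C9 belongs to the 2-methyleneallyl unit C9–C8(=C19), whose two methylene ends are interchangeable, so an allylic electrophile there cannot give a regioisomer.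

## Logic of the disconnections

**28 back to 25.** The bonds cut are the two acetyl C–O bonds (C2, C18) and the benzylic C–O bond at C7: 28 comes from 27, 27 from 26, 26 from 25. The reason is that acetates cannot be present while hydride and palladium remove the sulfone, so silyl ethers stand in for them and a 4-methoxybenzyl ether marks C7 as the oxygen that stays free. The gain is that all base-, hydride- and palladium-sensitive groups appear only in the last three steps. The demand is that fluoride leaves the benzyl-type ether alone and that the final oxidative debenzylation spares two allylic acetates and four alkenes.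

**25 back to 24.** A C10–S bond is added retrosynthetically. The phenylsulfonyl group is the handle that makes C10 nucleophilic, so an unactivated CH2–CH2 ring bond becomes a retron for carbanion alkylation. The forward step must deliver hydride at C10 and not at C12, and must keep C11=C12 as E.

**24 back to 23.** The C9–C10 ring bond is cut, opening the macrocycle to one chain that already holds C1, C2, C7 and both trisubstituted alkenes. The cut falls between two sp3 methylene carbons, so ring closure creates no permanent stereocentre and touches no alkene. The demand is intramolecular alkylation at high dilution, at the sulfonyl-bearing carbon.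

**23 back to 20.** The C9–Br bond and the benzyl-type C–O bond at C7 are traced back through 22 and 21 to 20, in which the 4-methoxybenzyl group sits on the C9 oxygen and C7 is a free hydroxyl. Moving the benzyl group from O9 to O7 through the cyclic acetal 21 protects C7 and frees C9 without a separate protection and deprotection pair. The demand is regioselective reductive opening of the acetal towards the primary oxygen, and bromination of a primary allylic alcohol next to silyl ethers.

**20 back to 16 and 19.** The C7–C8 bond is cut. This delivers the whole C8/C9/C19 unit as the small bromoalkene 19 and leaves C7 as an aldehyde. The forward alkenylation must set C7 (R) under reagent control, because the nearest stereocentre is five atoms away.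

**16 back to 13 and 6.** After functional-group changes (16 from 15, 15 from 14), the C1–C2 bond is cut. This is the only bond between two stereocentres, and its anti relationship is the signature of an E-γ-substituted allylboron reagent adding to an aldehyde. The cut divides the chain into two achiral halves of similar size. The forward step must control the absolute sense with a chiral catalyst, and the C7 carbon must stay at the ester level until the enal has reacted.

**6 back to 1 and 2.** The C16–B bond, the C16–O bond and the C10–S bond are cut: 6 from 5, 5 from 4, 4 from 1 and 2 through 3. Compound 1 already contains C10–C14, C1 and C15–C17 with the E alkene in place. The demands are allylic oxidation at the E methyl group of the distal alkene only, and borylation that keeps the new alkene E.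

**13 back to 7 and 11.** The C4–C5 bond is cut (12 from 10 and 11), then the C4–I and C3–H bonds (10 from 8 through 9) and one Si–O bond (8 from 7). A symmetrical four-carbon alkyne supplies C2, C3, C4 and C18, and the free hydroxyl decides which alkyne carbon receives the metal. The demand is net trans addition of hydrogen and carbon across the alkyne, so that C2 and C5 end cis.

**19 back to 17 and 18.** One allylic C–O bond is cut; a Williamson ether synthesis from two commercial compounds suffices.

## Other disconnections considered

**Alternative 1:** The cut is the C1–C2 ring bond between the two adjacent stereocentres. In the forward step the open-chain bromo-enal A1 (C16 allylic bromide, C2 enal, C18 acetate, C7 silyl ether, C9–C10 already joined) is treated with CrCl2 at high dilution. The allylchromium species adds through C1 to the aldehyde in a six-membered chair to give the macrocyclic alcohol A2.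
- In its favour: one operation forms the ring, the C1–C2 bond, the isopropenyl group and both stereocentres. It is convergent for E and Z bromide, the anti relationship is inherent, and divalent chromium tolerates the acetate and silyl ether. A2 needs only acetylation at C2 and desilylation at C7 to reach 28.
- Against it here: the absolute sense of the new C1/C2 pair must be relayed from C7 across the forming ring, and no reliable model predicts that. A wrong-handed anti pair is a diastereomer that cannot be corrected. A1 still needs the sp3–sp3 C9–C10 union made in the open chain, and an enal must coexist with an allylic bromide.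
- Comparison: on structure, the alternative closes at the most congested bond, the chosen plan at an unhindered methylene pair. On mechanism, both rely on a chair transition state for the anti pair, but the chosen plan sets its absolute sense with a catalyst in an acyclic setting, and its ring closure carries no stereochemical burden. On step economy the alternative is the better after ring closure (two steps against four) and carries no traceless group. The two are equal in that both close a fourteen-membered ring by C–C bond formation at high dilution.

**Alternative 2:** The cut is C14–C1, by a [3,3] shift. In the forward step the eighteen-membered lactone A3 (ester oxygen on C16, C15=C1 alkene, acyl carbon attached to C14) is converted with KN(SiMe3)2 and Me3SiCl into its silyl ketene acetal. This rearranges with ring contraction to the fourteen-membered acid A4.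
- In its favour: macrolactonisation is the most dependable way to close a large ring, the C–C bond then forms inside a preorganised ring without dilution, and the isopropenyl group is released by the rearrangement. On these points it is better than the chosen plan.
- Against it here: C14 of the target is a plain methylene, so the carboxyl group of A4 must be excised, for example by radical decarboxylation, over two or three steps before the route could join at 25. The chair or boat preference of a ring-contracting rearrangement is not predictable, so the configuration of C1 relative to C2 is uncertain. C2 would have to be set earlier by separate asymmetric chemistry.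
- Comparison: on structure, both plans carry a traceless group, but the sulfone leaves in one step. On mechanism, the concerted shift stakes C1 on transition-state geometry, whereas the chosen plan fixes C1 and C2 together before the ring exists. On step economy the alternative is the longer.

**Alternative 3:** The cut is the C3=C4 double bond. In the forward step the open-chain aldehyde phosphonate A5 (C3 aldehyde with the silyloxy group on C2, phosphonoacetate carbon C4) is treated with LiCl and i-Pr2NEt at high dilution. Intramolecular Horner–Wadsworth–Emmons olefination gives the macrocyclic ester A6 with the ester trans to C2.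
- In its favour: macrocyclic olefination under Masamune–Roush conditions is as well precedented as sulfone alkylation. The ester-trans-to-C2 geometry is the normal preference, C18 arrives on the right carbon, and no traceless group is needed. Ester reduction and desilylation would take A6 to 26 in two steps, equal to the two steps from 24 to 26.
- Against it here: the α-silyloxy aldehyde can epimerise at C2. α-Branched phosphonoacetates are less E-selective, and in a fourteen-membered ring strain may override the intrinsic preference. A5 must contain the C1/C2 pair without the C3=C4 alkene, so the enal allylboration is not available and the fragment synthesis would be longer.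
- Comparison: on structure, the chosen plan makes C3=C4 early with geometry fixed by alkyne trans-hydroalumination, whereas the alternative stakes that geometry on the ring closure. On mechanism, addition–elimination at a carbonyl carries a geometric risk that SN2 closure between sp3 carbons does not. On step economy the two are about equal after ring closure, and the alternative is probably longer before it.

Key step: step 16

Remark on the chemistry: the configurations of 23 and 24 were checked against 28 (C1 R, C2 S, C7 R, C11=C12 E, C2 and C18 trans) and need no correction. The facial preferences quoted for the chiral catalysts of steps 8 and 12 follow the accepted transition-state models of these catalyst classes; if either sense proved opposite, the enantiomeric catalyst would be used without other change. Compound 11 is taken as the commercial THF solution.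

## Route

Step 1
Reactants: 1 geraniol; 2 sodium benzenesulfinate
Product: 4 geranyl phenyl sulfone, via geranyl bromide 3 (not isolated)
Conditions: PBr3 (0.4 equiv), THF, −10 °C; then 2 (2 equiv), DMF, rt
Reagents that add atoms: none
Why: Low-temperature PBr3 bromination converts the primary allylic alcohol into the bromide without allylic transposition, and the soft sulfur of the sulfinate then displaces it (SN2 S-alkylation); the E alkene that becomes C11=C12 is not touched.

Step 2
Reactants: 4 geranyl phenyl sulfone
Product: 5 (2E,6E)-2,6-dimethyl-8-(phenylsulfonyl)octa-2,6-dien-1-ol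
Conditions: SeO2 (0.2 equiv), t-BuOOH (3 equiv), salicylic acid (0.1 equiv), CH2Cl2, 0 °C → rt
Reagents that add atoms: tert-butyl hydroperoxide, CC(C)(C)OO (terminal oxidant; oxygen passed on through catalytic SeO2, O=[Se]=O)
Why: Riley-type allylic oxidation (ene reaction, then [2,3]-sigmatropic shift) attacks the more electron-rich terminal alkene at its E methyl group; the alkene next to the electron-poor sulfonylmethyl group should react much more slowly.

Step 3
Reactants: 5 (2E,6E)-2,6-dimethyl-8-(phenylsulfonyl)octa-2,6-dien-1-ol
Product: 6 2-[(2E,6E)-2,6-dimethyl-8-(phenylsulfonyl)octa-2,6-dien-1-yl]-4,4,5,5-tetramethyl-1,3,2-dioxaborolane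
Conditions: [Pd(MeCN)4](BF4)2 (5 mol %), B2pin2 (1.2 equiv), DMSO/MeOH 1:1, 40 °C
Reagents that add atoms: bis(pinacolato)diboron, CC1(C)OB(B2OC(C)(C)C(C)(C)O2)OC1(C)C
Why: Pd-catalysed direct borylation of an allylic alcohol: the diboron reagent activates the hydroxyl, ionisation gives an η3-allylpalladium, and boron enters at the unsubstituted terminus, so the linear boronate should form with the chain trans to CH2B. Under phosphine-free conditions the allylic sulfone is a much poorer leaving group.

Step 4
Reactants: 7 2-butyne-1,4-diol
Product: 8 4-[(tert-butyldimethylsilyl)oxy]but-2-yn-1-ol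
Conditions: NaH (1.0 equiv), THF, 0 °C → rt; TBSCl (1.0 equiv)
Reagents that add atoms: tert-butyldimethylsilyl chloride, CC(C)(C)[Si](C)(C)Cl
Why: Monosilylation of a symmetrical diol through its sparingly soluble monosodium alkoxide, which is silylated faster than it equilibrates to the dialkoxide.

Step 5
Reactants: 8 4-[(tert-butyldimethylsilyl)oxy]but-2-yn-1-ol
Product: 10 (2Z)-4-[(tert-butyldimethylsilyl)oxy]-3-iodobut-2-en-1-ol, via cyclic alkenylaluminate 9 (not isolated)
Conditions: NaAlH2(OCH2CH2OMe)2 (1.6 equiv), THF, 0 °C → rt; EtOAc; then I2, THF, −78 → 0 °C
Reagents that add atoms: iodine, II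
Why: Hydroxyl-directed trans-hydroalumination of the propargylic alcohol puts hydride on C3 and aluminium on C4 in a five-membered alkoxyaluminate. Iodinolysis of the C–Al bond goes with retention, which fixes C2 and C18 trans across C3=C4; the silyl ether end cannot direct.

Step 6
Reactants: 10 (2Z)-4-[(tert-butyldimethylsilyl)oxy]-3-iodobut-2-en-1-ol; 11 (3-ethoxy-3-oxopropyl)zinc bromide
Product: 12 ethyl (4E)-4-{[(tert-butyldimethylsilyl)oxy]methyl}-6-hydroxyhex-4-enoate
Conditions: 11 (2.5 equiv), Pd2(dba)3 (2.5 mol %), SPhos (10 mol %), THF, rt → 40 °C
Reagents that add atoms: none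
Why: Negishi coupling of an alkenyl iodide with a zinc homoenolate goes with retention of alkene geometry, so C5 enters cis to C2. The ester is inert to the organozinc, and the free hydroxyl is carried as its zinc alkoxide when the reagent is in excess.

Step 7
Reactants: 12 ethyl (4E)-4-{[(tert-butyldimethylsilyl)oxy]methyl}-6-hydroxyhex-4-enoate
Product: 13 ethyl (4E)-4-{[(tert-butyldimethylsilyl)oxy]methyl}-6-oxohex-4-enoate
Conditions: MnO2 (15 equiv), CH2Cl2, rt
Reagents that add atoms: none
Why: MnO2 oxidises only the allylic alcohol, under neutral heterogeneous conditions that should neither isomerise the trisubstituted alkene nor affect the ester and silyl ether.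

Step 8
Reactants: 13 ethyl (4E)-4-{[(tert-butyldimethylsilyl)oxy]methyl}-6-oxohex-4-enoate; 6 the (E)-allylboronate
Product: 14 ethyl (4E,6S,7R,10E)-4-{[(tert-butyldimethylsilyl)oxy]methyl}-6-hydroxy-10-methyl-12-(phenylsulfonyl)-7-(prop-1-en-2-yl)dodeca-4,10-dienoate (target C1 R, C2 S)
Conditions: (R)-TRIP [(R)-3,3′-bis(2,4,6-triisopropylphenyl)-1,1′-binaphthyl-2,2′-diyl hydrogen phosphate] (5 mol %), 4 Å MS, toluene, −30 °C; aqueous NaHCO3 work-up
Reagents that add atoms: none
Why: Chiral phosphoric acid-catalysed allylboration: the boronate adds through its γ-carbon (C1) in a closed chair transition state with the E γ-substituent (the C14 chain) equatorial, which gives the anti C1/C2 pair and the isopropenyl group. The catalyst, hydrogen-bonded to a boronate oxygen and the formyl hydrogen, directs attack to the Re face of the enal (2S, hence 1R). Both partners are achiral, so the absolute configuration rests on the catalyst alone.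

Step 9
Reactants: 14 the (1R,2S) homoallylic alcohol
Product: 15 ethyl (4E,6S,7R,10E)-6-[(tert-butyldimethylsilyl)oxy]-4-{[(tert-butyldimethylsilyl)oxy]methyl}-10-methyl-12-(phenylsulfonyl)-7-(prop-1-en-2-yl)dodeca-4,10-dienoate
Conditions: TBSOTf (1.3 equiv), 2,6-lutidine (2 equiv), CH2Cl2, −78 → 0 °C
Reagents that add atoms: tert-butyldimethylsilyl trifluoromethanesulfonate, CC(C)(C)[Si](C)(C)OS(=O)(=O)C(F)(F)F
Why: A silyl triflate with a hindered pyridine base silylates the hindered secondary allylic alcohol at low temperature without enolising the ester or deprotonating the sulfone.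

Step 10
Reactants: 15 the bis-silyl ether ester
Product: 16 (4E,6S,7R,10E)-6-[(tert-butyldimethylsilyl)oxy]-4-{[(tert-butyldimethylsilyl)oxy]methyl}-10-methyl-12-(phenylsulfonyl)-7-(prop-1-en-2-yl)dodeca-4,10-dienal (C7 aldehyde)
Conditions: i-Bu2AlH (1.1 equiv), CH2Cl2, −78 °C; MeOH, then aqueous Rochelle salt
Reagents that add atoms: none
Why: Partial reduction of the ethyl ester with one equivalent of i-Bu2AlH at −78 °C stops at the aluminium hemiacetal, which gives the aldehyde on work-up; sulfone and silyl ethers are inert.

Step 11
Reactants: 17 4-methoxybenzyl alcohol; 18 2,3-dibromopropene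
Product: 19 1-{[(2-bromoprop-2-en-1-yl)oxy]methyl}-4-methoxybenzene (2-bromoallyl 4-methoxybenzyl ether)
Conditions: NaH (1.1 equiv), THF, 0 °C; 18 (1.2 equiv), Bu4NI (cat.), 0 °C → rt
Reagents that add atoms: none
Why: Williamson etherification: the alkoxide of 17 displaces the allylic bromide of 18, while the vinylic bromide is inert to SN2 attack.

Step 12
Reactants: 16 the C7 aldehyde; 19 2-bromoallyl 4-methoxybenzyl ether
Product: 20 open-chain (1R,2S,7R) C7 allylic alcohol with C8 methylene, C9 4-methoxybenzyl ether, C2 and C18 TBS ethers, C10 phenyl sulfone
Conditions: CrCl2 (10 mol %), chiral oxazoline–sulfonamide ligand N-[2-(4-isopropyl-4,5-dihydro-1,3-oxazol-2-yl)-6-methylphenyl]methanesulfonamide (12 mol %, enantiomer that directs Si-face addition), Et3N (12 mol %), NiCl2(2,9-dimethyl-1,10-phenanthroline) (2 mol %), Mn (2 equiv), Cp2ZrCl2 (1.2 equiv), LiCl (2 equiv), MeCN, rt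
Reagents that add atoms: none
Why: Catalytic asymmetric Nozaki–Hiyama–Kishi alkenylation: zerovalent nickel inserts into the vinylic C–Br bond of 19, the alkenyl group passes to chromium and adds to the aldehyde inside the chiral ligand sphere, and Si-face addition sets C7 as R. Cp2ZrCl2 frees the alkoxide from chromium and Mn returns chromium to its divalent state. Alkenylchromium species are not basic, so the sulfone, silyl ethers and trisubstituted alkenes should be left alone.

Step 13
Reactants: 20 the C7 alcohol with C9 4-methoxybenzyl ether
Product: 21 cyclic 4-methoxybenzylidene acetal of the C7/C9 diol (2-aryl-5-methylene-1,3-dioxane, aryl and C6 chain cis)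
Conditions: DDQ (1.2 equiv), 4 Å MS, CH2Cl2, −10 → 0 °C
Reagents that add atoms: none
Why: Under anhydrous conditions DDQ oxidises the 4-methoxybenzyl ether to an oxocarbenium ion, which the neighbouring C7 hydroxyl traps as the six-membered acetal with aryl group and C6 chain both equatorial. The acetal centre is lost in the next step.

Step 14
Reactants: 21 the 4-methoxybenzylidene acetal
Product: 22 open-chain C9 primary allylic alcohol with C7 4-methoxybenzyl ether (1R,2S,7R), C2 and C18 TBS ethers, C10 phenyl sulfone
Conditions: i-Bu2AlH (3 equiv), CH2Cl2, −78 → −20 °C; aqueous Rochelle salt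
Reagents that add atoms: none
Why: Reductive acetal opening: the aluminium hydride binds the less hindered oxygen (on C9), that C–O bond breaks and hydride adds to the oxocarbenium ion. The 4-methoxybenzyl group is left on the secondary C7 oxygen and the C9 hydroxyl is freed.

Step 15
Reactants: 22 the C9 alcohol
Product: 23 open-chain C10 phenyl sulfone with C9 allylic bromide, C7 4-methoxybenzyl ether, C2 and C18 TBS ethers (1R,2S,7R)
Conditions: CBr4 (1.3 equiv), PPh3 (1.4 equiv), 2,6-lutidine (0.5 equiv), CH2Cl2, −20 → 0 °C; used at once
Reagents that add atoms: carbon tetrabromide, BrC(Br)(Br)Br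
Why: Appel bromination of the primary allylic alcohol under nearly neutral conditions. Direct and transposed displacement give the same bromide because C9 and C19 are equivalent, and silyl ethers, benzyl-type ether and sulfone are unaffected.

Step 16
Reactants: 23 the bromo sulfone
Product: 24 macrocyclic 10-phenylsulfonyl compound (C10 epimers; 1R,2S,7R), C7 4-methoxybenzyl ether, C2 and C18 TBS ethers
Conditions: KN(SiMe3)2 (1.3 equiv), THF, −20 → 0 °C; 23 added over 8 h by syringe pump, final concentration 0.002 M
Reagents that add atoms: none
Why: KN(SiMe3)2 removes a C10 proton to give the potassium allyl sulfone carbanion, which displaces bromide from the 2-substituted allyl unit and forms the C9–C10 bond. The closest known reaction type is the intramolecular alkylation of sulfone-stabilised allylic carbanions by allylic halides, used for fourteen-membered terpenoid carbocycles. The ring closes in the 14-exo-tet mode, or in the degenerate SN2′ (14-exo-trig) mode, which gives the same product because C9 and C19 are interchangeable. No permanent stereocentre is formed: C10 becomes a transient centre, obtained as epimers and removed in step 17. The step needs alkylation at the sulfonyl-bearing carbon and not at C12; this is the normal preference of allyl sulfone anions and is reinforced here because attack through C12 would create a quaternary centre in a twelve-membered ring. It also needs ring closure to outrun chain growth, which slow addition into dilute base at a temperature where cyclisation is fast should secure. Neither trisubstituted alkene takes part, so both geometries and C1, C2 and C7 should pass through unchanged.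

Step 17
Reactants: 24 the macrocyclic sulfone
Product: 25 macrocycle with C10 methylene, C7 4-methoxybenzyl ether, C2 and C18 TBS ethers (1R,2S,7R)
Conditions: PdCl2(dppp) (10 mol %), LiBHEt3 (3 equiv), THF, 0 °C → rt
Reagents that add atoms: none
Why: Pd-catalysed reductive desulfonylation: zerovalent palladium ionises the allylic C10–S bond and hydride from LiBHEt3 is passed through palladium to the less substituted allyl terminus C10, restoring the E C11=C12 alkene. The chelating dppp ligand favours fast hydride transfer over syn–anti isomerisation, and allylic silyl and benzyl-type ethers are not ionised.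

Step 18
Reactants: 25 the bis-silyl ether macrocycle
Product: 26 macrocyclic C2, C18 diol with C7 4-methoxybenzyl ether
Conditions: Bu4NF (3 equiv), THF, 0 °C → rt
Reagents that add atoms: none
Why: Fluoride cleaves both silyl ethers through Si–F bond formation; the 4-methoxybenzyl ether and the alkenes are inert.

Step 19
Reactants: 26 the diol
Product: 27 macrocyclic C2, C18 diacetate with C7 4-methoxybenzyl ether
Conditions: Ac2O (4 equiv), pyridine, DMAP (cat.), CH2Cl2, 0 °C → rt
Reagents that add atoms: acetic anhydride, CC(=O)OC(C)=O
Why: DMAP-catalysed acylation of the primary and the hindered secondary allylic alcohol; C7 is still masked, which distinguishes it from C2 and C18.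

Step 20
Reactants: 27 the diacetate 4-methoxybenzyl ether
Product: 28 target, (1R,2S,7R)-2-acetoxy-18-acetoxy-7-hydroxycembra-3,8(19),11,15-tetraene (3E by the sequence rule, 11E)
Conditions: DDQ (1.5 equiv), CH2Cl2/pH 7 phosphate buffer 10:1, 0 °C
Reagents that add atoms: none
Why: Oxidative debenzylation: DDQ abstracts the benzylic hydride of the electron-rich ether and water hydrolyses the oxocarbenium ion to 4-methoxybenzaldehyde and the C7 alcohol. Acetates and unactivated alkenes do not react, and a simple allylic alcohol is oxidised only slowly by DDQ.

## Compound list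

1 | geraniol | CC(C)=CCC/C(C)=C/CO | starting material
2 | sodium benzenesulfinate | [Na+].[O-]S(=O)c1ccccc1 | starting material
3 | geranyl bromide (not isolated) | CC(C)=CCC/C(C)=C/CBr | intermediate
4 | geranyl phenyl sulfone, (2E)-3,7-dimethylocta-2,6-dien-1-yl phenyl sulfone | CC(C)=CCC/C(C)=C/CS(=O)(=O)c1ccccc1 | intermediate
5 | (2E,6E)-2,6-dimethyl-8-(phenylsulfonyl)octa-2,6-dien-1-ol | OC/C(C)=C/CC/C(C)=C/CS(=O)(=O)c1ccccc1 | intermediate
6 | 2-[(2E,6E)-2,6-dimethyl-8-(phenylsulfonyl)octa-2,6-dien-1-yl]-4,4,5,5-tetramethyl-1,3,2-dioxaborolane | CC1(C)OB(C/C(C)=C/CC/C(C)=C/CS(=O)(=O)c2ccccc2)OC1(C)C | intermediate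
7 | 2-butyne-1,4-diol | OCC#CCO | starting material
8 | 4-[(tert-butyldimethylsilyl)oxy]but-2-yn-1-ol | OCC#CCO[Si](C)(C)C(C)(C)C | intermediate
9 | sodium 2,2-bis(2-methoxyethoxy)-3-{[(tert-butyldimethylsilyl)oxy]methyl}-2,5-dihydro-1,2-oxaluminol-2-uide, cyclic alkenylaluminate (not isolated) | [Na+].COCCO[Al-]1(OCCOC)OCC=C1CO[Si](C)(C)C(C)(C)C | intermediate
10 | (2Z)-4-[(tert-butyldimethylsilyl)oxy]-3-iodobut-2-en-1-ol | OC/C=C(\I)CO[Si](C)(C)C(C)(C)C | intermediate
11 | (3-ethoxy-3-oxopropyl)zinc bromide | CCOC(=O)CC[Zn]Br | starting material
12 | ethyl (4E)-4-{[(tert-butyldimethylsilyl)oxy]methyl}-6-hydroxyhex-4-enoate | CCOC(=O)CC/C(CO[Si](C)(C)C(C)(C)C)=C\CO | intermediate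
13 | ethyl (4E)-4-{[(tert-butyldimethylsilyl)oxy]methyl}-6-oxohex-4-enoate | CCOC(=O)CC/C(CO[Si](C)(C)C(C)(C)C)=C\C=O | intermediate
14 | ethyl (4E,6S,7R,10E)-4-{[(tert-butyldimethylsilyl)oxy]methyl}-6-hydroxy-10-methyl-12-(phenylsulfonyl)-7-(prop-1-en-2-yl)dodeca-4,10-dienoate | O=S(=O)(c1ccccc1)C/C=C(\C)CC[C@H](C(=C)C)[C@@H](O)/C=C(/CO[Si](C)(C)C(C)(C)C)CCC(=O)OCC | intermediate
15 | 6-O-TBS ether of 14 | O=S(=O)(c1ccccc1)C/C=C(\C)CC[C@H](C(=C)C)[C@@H](O[Si](C)(C)C(C)(C)C)/C=C(/CO[Si](C)(C)C(C)(C)C)CCC(=O)OCC | intermediate
16 | C7 aldehyde corresponding to 15 (dodeca-4,10-dienal) | O=S(=O)(c1ccccc1)C/C=C(\C)CC[C@H](C(=C)C)[C@@H](O[Si](C)(C)C(C)(C)C)/C=C(/CO[Si](C)(C)C(C)(C)C)CCC=O | intermediate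
17 | 4-methoxybenzyl alcohol | OCc1ccc(OC)cc1 | starting material
18 | 2,3-dibromopropene | C=C(Br)CBr | starting material
19 | 2-bromoallyl 4-methoxybenzyl ether | C=C(Br)COCc1ccc(OC)cc1 | intermediate
20 | open-chain (1R,2S,7R) C7 alcohol, C9 4-methoxybenzyl ether, C2/C18 TBS ethers, C10 phenyl sulfone | O=S(=O)(c1ccccc1)C/C=C(\C)CC[C@H](C(=C)C)[C@@H](O[Si](C)(C)C(C)(C)C)/C=C(/CO[Si](C)(C)C(C)(C)C)CC[C@@H](O)C(=C)COCc1ccc(OC)cc1 | intermediate
21 | C7/C9 4-methoxybenzylidene acetal (cis-2-aryl-4-alkyl-5-methylene-1,3-dioxane) | O=S(=O)(c1ccccc1)C/C=C(\C)CC[C@H](C(=C)C)[C@@H](O[Si](C)(C)C(C)(C)C)/C=C(/CO[Si](C)(C)C(C)(C)C)CC[C@H]1O[C@@H](c2ccc(OC)cc2)OCC1=C | intermediate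
22 | open-chain C9 alcohol, C7 4-methoxybenzyl ether (1R,2S,7R) | O=S(=O)(c1ccccc1)C/C=C(\C)CC[C@H](C(=C)C)[C@@H](O[Si](C)(C)C(C)(C)C)/C=C(/CO[Si](C)(C)C(C)(C)C)CC[C@@H](OCc1ccc(OC)cc1)C(=C)CO | intermediate
23 | open-chain C10 phenyl sulfone with C9 allylic bromide (1R,2S,7R) | O=S(=O)(c1ccccc1)C/C=C(\C)CC[C@H](C(=C)C)[C@@H](O[Si](C)(C)C(C)(C)C)/C=C(/CO[Si](C)(C)C(C)(C)C)CC[C@@H](OCc1ccc(OC)cc1)C(=C)CBr | intermediate
24 | 10-phenylsulfonyl macrocycle (C10 epimers) | C=C1CC(S(=O)(=O)c2ccccc2)/C=C(\C)CC[C@H](C(=C)C)[C@@H](O[Si](C)(C)C(C)(C)C)/C=C(/CO[Si](C)(C)C(C)(C)C)CC[C@H]1OCc2ccc(OC)cc2 | intermediate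
25 | desulfonylated macrocycle, C2/C18 TBS ethers, C7 4-methoxybenzyl ether | C=C1CC/C=C(\C)CC[C@H](C(=C)C)[C@@H](O[Si](C)(C)C(C)(C)C)/C=C(/CO[Si](C)(C)C(C)(C)C)CC[C@H]1OCc2ccc(OC)cc2 | intermediate
26 | macrocyclic C2, C18 diol, C7 4-methoxybenzyl ether | C=C1CC/C=C(\C)CC[C@H](C(=C)C)[C@@H](O)/C=C(/CO)CC[C@H]1OCc2ccc(OC)cc2 | intermediate
27 | macrocyclic C2, C18 diacetate, C7 4-methoxybenzyl ether | C=C1CC/C=C(\C)CC[C@H](C(=C)C)[C@@H](OC(C)=O)/C=C(/COC(C)=O)CC[C@H]1OCc2ccc(OC)cc2 | intermediate
28 | target, (1R,2S,7R)-2,18-diacetoxy-7-hydroxycembra-3,8(19),11,15-tetraene | C=C1CC/C=C(\C)CC[C@H](C(=C)C)[C@@H](OC(C)=O)/C=C(/COC(C)=O)CC[C@H]1O | target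

## Step count and least certain steps

Total step count: 20 (the telescoped step 1 counted once). Longest linear sequence: 16 steps, from 7 through steps 4–10 and 12–20 to 28 (15 steps from 1).

**Step 16 (key step).** Intermolecular alkylation could outrun ring closure if the carbanion accumulates, giving chain growth. Alkylation through C12, or base-induced migration of the allyl sulfone double bond into conjugation, are lesser risks. The fallback changes the ring-closing event: the C9–C10 bond is made between molecules and the ring is closed at C7–C8. It sets out from 15. KN(SiMe3)2 (1.05 equiv, THF, −78 °C) deprotonates the sulfone in preference to the far less acidic ester, and alkylation with 18 should give the C10 2-bromoallyl sulfone ester F1. i-Bu2AlH at −78 °C should give the bromo-aldehyde F2. Intramolecular Nozaki–Hiyama–Kishi alkenylation at high dilution (CrCl2, NiCl2(2,9-dimethyl-1,10-phenanthroline), Mn, Cp2ZrCl2, the chiral sulfonamide ligand) should give the macrocyclic C7 alcohol F3. 4-Methoxybenzyl trichloroacetimidate with catalytic La(OTf)3 brings the route back at 24. In this fallback C7 is set during ring closure; if facial control were poor, the oxidation and reduction sequence of the step 12 fallback would be applied to the ring.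

**Step 3.** The allylic sulfone might be ionised in competition, the E geometry could erode through syn–anti isomerisation of the allylpalladium intermediate, and the boronate could protodeboronate on isolation. The fallback replaces in-flask activation of the hydroxyl by a preformed leaving group. It sets out from 5: methyl chloroformate and pyridine give the allylic methyl carbonate F4, and Miyaura-type allylic borylation (Pd2(dba)3, B2pin2, DMSO, rt to 50 °C), in which the released methoxide activates the diboron reagent, comes back at 6.

**Step 8.** The catalyst may discriminate the enal faces poorly with a β-methyl, γ-alkyl boronate and a β,β-disubstituted enal, or uncatalysed background addition may lower the enantiomeric purity; the anti relationship itself is secure. The fallback replaces boron by chromium and bypasses 6. It sets out from 5: CBr4 and PPh3 give the allylic bromide F5, and catalytic asymmetric Nozaki–Hiyama–Kishi allylation of 13 (CrCl2, chiral oxazoline–sulfonamide or bis(oxazolinyl)carbazole ligand, Mn, Cp2ZrCl2, THF) should give the anti adduct through a chair transition state whatever the bromide geometry. It comes back at 14.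

**Step 12.** Facial selection at an unbranched aldehyde far from any stereocentre may be insufficient, and low-valent nickel could attack the allylic sulfone. The fallback separates bond formation from stereocontrol. It sets out from 16: ligand-free coupling with 19 (CrCl2, NiCl2 cat., DMSO/THF) gives the C7 epimer mixture F6, Dess–Martin periodinane gives the α-methylene ketone F7, and (S)-2-methyl-CBS-oxazaborolidine with catecholborane (toluene, −78 °C), in which the branched alkenyl group acts as the large substituent, should give the 7R alcohol. It comes back at 20.

**Step 17.** Hydride may be delivered at C12 instead of C10 (alkene transposition to C10=C11), or C11=C12 may equilibrate between E and Z through the allylpalladium intermediate. The fallback changes the mechanism from palladium hydride transfer to single-electron C–S cleavage: sodium amalgam with Na2HPO4 in MeOH/THF at −20 °C, applied to 24 and returning at 25. It makes no new compound (F0).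

## Further compounds

F1 | step 16 | ethyl ester 15 alkylated at C10 with a 2-bromoallyl group (C10 epimers) | C=C(Br)CC(S(=O)(=O)c1ccccc1)/C=C(\C)CC[C@H](C(=C)C)[C@@H](O[Si](C)(C)C(C)(C)C)/C=C(/CO[Si](C)(C)C(C)(C)C)CCC(=O)OCC
F2 | step 16 | C7 aldehyde corresponding to F1 | C=C(Br)CC(S(=O)(=O)c1ccccc1)/C=C(\C)CC[C@H](C(=C)C)[C@@H](O[Si](C)(C)C(C)(C)C)/C=C(/CO[Si](C)(C)C(C)(C)C)CCC=O
F3 | step 16 | 10-phenylsulfonyl macrocycle with free (7R) hydroxyl | C=C1CC(S(=O)(=O)c2ccccc2)/C=C(\C)CC[C@H](C(=C)C)[C@@H](O[Si](C)(C)C(C)(C)C)/C=C(/CO[Si](C)(C)C(C)(C)C)CC[C@H]1O
F4 | step 3 | methyl (2E,6E)-2,6-dimethyl-8-(phenylsulfonyl)octa-2,6-dien-1-yl carbonate | COC(=O)OC/C(C)=C/CC/C(C)=C/CS(=O)(=O)c1ccccc1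
F5 | step 8 | [(2E,6E)-8-bromo-3,7-dimethylocta-2,6-dien-1-yl]sulfonylbenzene | BrC/C(C)=C/CC/C(C)=C/CS(=O)(=O)c1ccccc1
F6 | step 12 | C7 epimer mixture of 20 | O=S(=O)(c1ccccc1)C/C=C(\C)CC[C@H](C(=C)C)[C@@H](O[Si](C)(C)C(C)(C)C)/C=C(/CO[Si](C)(C)C(C)(C)C)CCC(O)C(=C)COCc1ccc(OC)cc1
F7 | step 12 | C7 ketone (α-methylene ketone) corresponding to 20 | O=S(=O)(c1ccccc1)C/C=C(\C)CC[C@H](C(=C)C)[C@@H](O[Si](C)(C)C(C)(C)C)/C=C(/CO[Si](C)(C)C(C)(C)C)CCC(=O)C(=C)COCc1ccc(OC)cc1
F0 | step 17 | none | none
A1 | alternative 1 | open-chain C16 allylic bromide with C2 enal, 18-acetate, 7-silyl ether (7R) | BrC/C(C)=C/CC/C(C)=C/CCC(=C)[C@H](O[Si](C)(C)C(C)(C)C)CC/C(COC(C)=O)=C\C=O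
A2 | alternative 1 | (1R,2S,7R) macrocyclic C2 alcohol, 18-acetate, 7-silyl ether | C=C1CC/C=C(\C)CC[C@H](C(=C)C)[C@@H](O)/C=C(/COC(C)=O)CC[C@H]1O[Si](C)(C)C(C)(C)C
A3 | alternative 2 | eighteen-membered lactone (C16 ester oxygen, E C15=C1 alkene, acyl carbon on C14) | O=C1CC/C(C)=C/CCC(=C)[C@H](OCc2ccc(OC)cc2)CC/C(CO[Si](C)(C)C(C)(C)C)=C\[C@H](O[Si](C)(C)C(C)(C)C)/C=C(\C)CO1
A4 | alternative 2 | fourteen-membered carbocycle with C14 carboxylic acid (C14 epimers) | C=C1CC/C=C(\C)CC(C(=O)O)[C@H](C(=C)C)[C@@H](O[Si](C)(C)C(C)(C)C)/C=C(/CO[Si](C)(C)C(C)(C)C)CC[C@H]1OCc2ccc(OC)cc2
A5 | alternative 3 | open-chain C3 aldehyde (2-silyloxy) with C4 dimethyl phosphonoacetate terminus | O=C[C@H](O[Si](C)(C)C(C)(C)C)[C@@H](C(=C)C)CC/C(C)=C/CCC(=C)[C@H](OCc1ccc(OC)cc1)CCC(C(=O)OC)P(=O)(OC)OC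
A6 | alternative 3 | macrocyclic methyl ester with C18 as carboxyl, ester trans to C2 | C=C1CC/C=C(\C)CC[C@H](C(=C)C)[C@@H](O[Si](C)(C)C(C)(C)C)/C=C(/C(=O)OC)CC[C@H]1OCc2ccc(OC)cc2
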